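## Retrosynthetic overview

1. Feature: on the cyclobutane (C1 = CH–CO2Me, C2 = CH–CO2H, C3 beside C2, C4 beside C1), C3 and C4 each carry a CH3 on the face of the C1/C2 carboxyls and, on the other face, a pyranone C6 at the acid oxidation level. This is the pattern of a cis-fused succinimide (3-azabicyclo[3.2.0]heptane-2,4-dione) methylated at both ring-fusion carbons.
2. C1 ester / C2 acid ⇐ quinidine-mediated methanolysis of the meso C1/C2 anhydride as the last step. All earlier intermediates stay meso, so the two-directional steps give no regioisomers and no methyl ester meets the dianion.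
3. Both pyranones ⇐ twofold aldol of the C3/C4 dialdehyde with the dianion of ethyl 2-methylacetoacetate, then oxidation, lactonisation and O-methylation. The dialdehyde comes from the N-Boc imide by reduction and reoxidation; aldehydes are used because a second acyl transfer from an acyclic neopentyl acyl donor is judged unreliable.
4. C3–CH3 and C4–CH3 ⇐ twofold enolate methylation of the PMB imide diacid, which is one step from the commercial cis,trans,cis dianhydride.
5. Ring order: cyclobutane bought → imide ring (step 1, temporary) → both pyranone rings together (step 10) → C1/C2 anhydride ring (step 12, opened in step 13).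

Key step: step 2

Remark: "upper face" means the face of the C1/C2 carboxyl groups. The sense of the alkaloid-mediated methanolysis is assumed to be that of unsubstituted cis-cyclobutane-1,2-dicarboxylic anhydride, which points to quinidine for 22; quinine gives the antipode and is the switch if the sense proves reversed.

## Route

Step 1
Reactants: 1 cis,trans,cis-cyclobutane-1,2,3,4-tetracarboxylic dianhydride; 2 4-methoxybenzylamine
Product: 5 cis,trans,cis-cyclobutane-1,2,3,4-tetracarboxylic acid 3,4-[N-(4-methoxybenzyl)imide], via amic acid anhydride 3 (not isolated), via imide anhydride 4 (not isolated)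
Conditions: 1 (3 equiv), DMF, 0 °C, slow addition of 2 (1 equiv); Ac2O, NaOAc (cat.), 80 °C; H2O, 60 °C; NaHCO3 extraction, acidify, EtOAc
Reagents that add atoms: water, O
Why: Anhydride aminolysis followed by Ac2O cyclodehydration closes the succinimide on one cis pair of carbonyls and hydrolysis frees the other pair as the diacid; the excess of 1 keeps the opening to one ring and ends as the water-soluble tetraacid, and the ring constraints leave the cis,trans,cis configuration untouched.

Step 2
Reactants: 5 imide diacid
Product: 7 3,4-dimethyl imide diacid (both CH3 on the upper face), via monomethyl imide diacid 6 (not isolated)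
Conditions: LDA (3.2 equiv), THF–DMPU, −78 °C; MeI (1.1 equiv), −78 → −40 °C; LDA (1.3 equiv), −78 °C; MeI (2 equiv), −78 → 0 °C; 1 M HCl
Reagents that add atoms: iodomethane, CI
Why: Two equivalents of amide base turn the acids into lithium carboxylates and the third removes the C3–H next to an imide carbonyl; the enolate is C-methylated by SN2 attack on iodomethane and the cycle is repeated at C4, which is α-alkylation of a cyclic imide enolate as used at the ring-fusion carbons of cis-bicyclic succinimides and lactams. No ring is closed. Both new quaternary centres are set by the ring fusion: the planar enolate carbon belongs to the cyclobutane and to the imide ring, a trans-fused 3-azabicyclo[3.2.0]heptanedione is out of reach, so methyl enters on the convex face that the hydrogen left (retention) and ends cis to the C1/C2 carboxyls. The step needs selectivity for the imide α-C–H over the C1/C2 C–H bonds, which the carboxylate charge secures because deprotonation there would require a carboxylate dianion. It also needs C- over O-methylation, which is usual for a lithium enolate with iodomethane, and lithium carboxylates should not be esterified at these temperatures. Fragmentation of the four-membered ring by β-elimination is not expected, since the ring bonds to C1 and C2 lie nearly orthogonal to the enolate π system and the leaving carbon would be the α-carbanion of a carboxylate.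

Step 3
Reactants: 7 dimethyl imide diacid
Product: 8 di-tert-butyl ester of 7
Conditions: t-BuOC(=NH)CCl3 (4 equiv), BF3·OEt2 (cat.), CH2Cl2–THF, rt
Reagents that add atoms: tert-butyl 2,2,2-trichloroacetimidate, CC(C)(C)OC(=N)C(Cl)(Cl)Cl
Why: Acid-catalysed O-tert-butylation with the trichloroacetimidate alkylates the carboxyl oxygens without activating the acyl carbons, so the cis diacid cannot close to its anhydride and C1/C2 are not epimerised.

Step 4
Reactants: 8 N-PMB imide diester
Product: 9 N–H imide diester
Conditions: CAN (4 equiv), MeCN–H2O, 0 °C → rt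
Reagents that add atoms: none
Why: Oxidative N-debenzylation, in which single-electron oxidation of the anisyl ring gives a benzylic cation that is hydrated and collapses to the N–H imide and anisaldehyde, conditions that tert-butyl esters tolerate.

Step 5
Reactants: 9 N–H imide diester
Product: 10 N-Boc imide diester
Conditions: Boc2O (1.5 equiv), DMAP (cat.), Et3N, CH2Cl2, rt
Reagents that add atoms: di-tert-butyl dicarbonate, CC(C)(C)OC(=O)OC(=O)OC(C)(C)C
Why: DMAP-catalysed N-acylation of the acidic imide N–H gives the N-Boc imide, whose ring carbonyls are now activated like those of an N-acyl carbamate.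

Step 6
Reactants: 10 N-Boc imide diester
Product: 12 di-tert-butyl 3,4-bis(hydroxymethyl)-3,4-dimethylcyclobutane-1,2-dicarboxylate, via hydroxymethyl N-Boc amide 11 (not isolated)
Conditions: LiBH4 (4 equiv), THF, MeOH (2 equiv), 0 °C → rt
Reagents that add atoms: none
Why: Hydride reduction of an N-acyl carbamate, as in the reductive removal of oxazolidinone auxiliaries; the first reduction opens the ring to the hydroxymethyl N-Boc amide, which is reduced in turn with loss of tert-butyl carbamate, while tert-butyl esters react far more slowly with LiBH4.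

Step 7
Reactants: 12 diol
Product: 13 di-tert-butyl 3,4-diformyl-3,4-dimethylcyclobutane-1,2-dicarboxylate
Conditions: (COCl)2, DMSO, CH2Cl2, −78 °C; Et3N, −78 → 0 °C; used directly
Reagents that add atoms: none
Why: Swern oxidation converts both neopentyl hydroxyls to alkoxysulfonium ions before base is added, so no lactol can form and over-oxidation to a lactone is avoided; the aldehydes have no α-hydrogen.

Step 8
Reactants: 13 dialdehyde; 14 ethyl 2-methylacetoacetate
Product: 16 bis(δ-hydroxy-β-keto ester), via dianion 15 (not isolated)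
Conditions: 14 (5 equiv), NaH, THF, 0 °C; n-BuLi, 0 °C; 13 added at −78 °C, → −10 °C; AcOH
Reagents that add atoms: none
Why: Weiler dianion aldol addition in which the γ-carbon of the 1,3-dicarbonyl dianion adds to each non-enolisable aldehyde; excess dianion and warming should reopen any lactolate formed between the first alkoxide and the neighbouring aldehyde, proton transfer from the shielded C–H bonds α to the tert-butyl esters should be slow, and the new carbinol and methine centres are mixtures that steps 9 and 10 erase.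

Step 9
Reactants: 16 bis(δ-hydroxy-β-keto ester)
Product: 17 bis(3,5-dioxo ester)
Conditions: Dess–Martin periodinane (3 equiv), NaHCO3, CH2Cl2, 0 °C → rt
Reagents that add atoms: none
Why: Dess–Martin oxidation of β-hydroxy ketones to the largely enolised 1,3-diketones, under conditions that leave the active methylene and the tert-butyl esters alone.

Step 10
Reactants: 17 bis(3,5-dioxo ester)
Product: 18 di-tert-butyl 3,4-bis(4-hydroxy-3-methyl-2-oxo-2H-pyran-6-yl)-3,4-dimethylcyclobutane-1,2-dicarboxylate
Conditions: DBU (4 equiv), PhMe, rt → 50 °C; dilute HCl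
Reagents that add atoms: none
Why: Base-mediated lactonisation (6-exo-trig attack of the C5 enol oxygen on the ethyl ester) and enolisation give each 4-hydroxy-2-pyranone, the aromatic pyranone enolate being the thermodynamic sink, and the methine stereocentres disappear.

Step 11
Reactants: 18 bis(4-hydroxypyranone)
Product: 19 di-tert-butyl 3,4-bis(4-methoxy-3-methyl-2-oxo-2H-pyran-6-yl)-3,4-dimethylcyclobutane-1,2-dicarboxylate
Conditions: Me2SO4 (3 equiv), K2CO3, acetone, rt → 40 °C
Reagents that add atoms: dimethyl sulfate, COS(=O)(=O)OC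
Why: O-alkylation of the vinylogous acid with dimethyl sulfate under carbonate conditions, which with 3-alkyl-4-hydroxy-2-pyranones normally gives the 4-methoxy-2-pyranone rather than the 2-methoxy-4-pyranone isomer.

Step 12
Reactants: 19 bis(4-methoxypyranone) diester
Product: 21 meso C1/C2 cyclic anhydride, via bis-pyranone diacid 20 (not isolated)
Conditions: TFA–CH2Cl2 (1:2), rt; evaporate; Ac2O, 60 °C; evaporate
Reagents that add atoms: none
Why: Acidolysis of the tert-butyl esters with loss of isobutene, then cyclodehydration of the cis-1,2-diacid through the mixed anhydride; only the cis diacid can close, so any material epimerised at C1 or C2 is left behind.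

Step 13
Reactants: 21 meso anhydride
Product: 22 target half ester
Conditions: quinidine (1.1 equiv), MeOH (5 equiv), PhMe–CH2Cl2, −55 °C; 1 M HCl wash
Reagents that add atoms: methanol, CO
Why: Alkaloid-mediated desymmetrising alcoholysis of a meso cyclic anhydride, in which quinidine as chiral general base should deliver methanol to the carbonyl on the R-configured fusion carbon so that C1 becomes the ester and C2 the acid; the cis relationship is untouched and the enantiomeric purity can be raised by crystallisation.

## Compound list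

1 | cis,trans,cis-cyclobutane-1,2,3,4-tetracarboxylic 1,2:3,4-dianhydride (meso) | O=C5[C@@H]1[C@H](C(=O)O5)[C@@H](C(=O)OC6=O)[C@H]16 | starting material
2 | 4-methoxybenzylamine | COc1ccc(CN)cc1 | starting material
3 | amic acid anhydride: C1/C2 anhydride, C3 CO2H, C4 CONH-PMB, cis,trans,cis (racemic) | O=C5[C@@H]1[C@H](C(=O)O5)[C@@H](C(=O)O)[C@H]1C(=O)NCc1ccc(OC)cc1 | intermediate
4 | cis,trans,cis-cyclobutanetetracarboxylic 1,2-anhydride 3,4-[N-(4-methoxybenzyl)imide] (meso) | O=C5[C@@H]1[C@H](C(=O)O5)[C@H]2C(=O)N(Cc3ccc(OC)cc3)C(=O)[C@@H]12 | intermediate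
5 | cis,trans,cis-cyclobutane-1,2,3,4-tetracarboxylic acid 3,4-[N-(4-methoxybenzyl)imide] (meso; CO2H groups on the upper face, imide ring on the lower face) | OC(=O)[C@@H]1[C@H](C(=O)O)[C@H]2C(=O)N(Cc3ccc(OC)cc3)C(=O)[C@@H]12 | intermediate
6 | 3-methyl derivative of 5, CH3 on the upper face (racemic) | OC(=O)[C@@H]1[C@H](C(=O)O)[C@@]2(C)C(=O)N(Cc3ccc(OC)cc3)C(=O)[C@@H]12 | intermediate
7 | 3,4-dimethyl derivative of 5, both CH3 on the upper face, cis to the C1/C2 carboxyls (meso) | OC(=O)[C@@H]1[C@H](C(=O)O)[C@@]2(C)C(=O)N(Cc3ccc(OC)cc3)C(=O)[C@@]12C | intermediate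
8 | di-tert-butyl ester of 7 | CC(C)(C)OC(=O)[C@@H]1[C@H](C(=O)OC(C)(C)C)[C@@]2(C)C(=O)N(Cc3ccc(OC)cc3)C(=O)[C@@]12C | intermediate
9 | N–H imide di-tert-butyl ester | CC(C)(C)OC(=O)[C@@H]1[C@H](C(=O)OC(C)(C)C)[C@@]2(C)C(=O)NC(=O)[C@@]12C | intermediate
10 | N-Boc imide di-tert-butyl ester | CC(C)(C)OC(=O)[C@@H]1[C@H](C(=O)OC(C)(C)C)[C@@]2(C)C(=O)N(C(=O)OC(C)(C)C)C(=O)[C@@]12C | intermediate
11 | di-tert-butyl 3-(hydroxymethyl)-4-[(tert-butoxycarbonyl)carbamoyl]-3,4-dimethylcyclobutane-1,2-dicarboxylate (racemic) | CC(C)(C)OC(=O)[C@@H]1[C@H](C(=O)OC(C)(C)C)[C@@](C)(CO)[C@@]1(C)C(=O)NC(=O)OC(C)(C)C | intermediate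
12 | di-tert-butyl 3,4-bis(hydroxymethyl)-3,4-dimethylcyclobutane-1,2-dicarboxylate (meso; CH2OH on the lower face, CH3 and esters on the upper face) | CC(C)(C)OC(=O)[C@@H]1[C@H](C(=O)OC(C)(C)C)[C@@](C)(CO)[C@@]1(C)CO | intermediate
13 | di-tert-butyl 3,4-diformyl-3,4-dimethylcyclobutane-1,2-dicarboxylate (meso) | CC(C)(C)OC(=O)[C@@H]1[C@H](C(=O)OC(C)(C)C)[C@@](C)(C=O)[C@@]1(C)C=O | intermediate
14 | ethyl 2-methylacetoacetate | CCOC(=O)C(C)C(C)=O | starting material
15 | sodium lithium dianion (dienolate) of 14 | [Na+].[Li+].C=C([O-])C(C)=C([O-])OCC | intermediate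
16 | di-tert-butyl 3,4-bis(5-ethoxy-1-hydroxy-4-methyl-3,5-dioxopentyl)-3,4-dimethylcyclobutane-1,2-dicarboxylate (diastereomer mixture at carbinol and methine carbons) | CC(C)(C)OC(=O)[C@@H]1[C@H](C(=O)OC(C)(C)C)[C@@](C)(C(O)CC(=O)C(C)C(=O)OCC)[C@@]1(C)C(O)CC(=O)C(C)C(=O)OCC | intermediate
17 | di-tert-butyl 3,4-bis(5-ethoxy-4-methyl-1,3,5-trioxopentyl)-3,4-dimethylcyclobutane-1,2-dicarboxylate | CC(C)(C)OC(=O)[C@@H]1[C@H](C(=O)OC(C)(C)C)[C@@](C)(C(=O)CC(=O)C(C)C(=O)OCC)[C@@]1(C)C(=O)CC(=O)C(C)C(=O)OCC | intermediate
18 | di-tert-butyl 3,4-bis(4-hydroxy-3-methyl-2-oxo-2H-pyran-6-yl)-3,4-dimethylcyclobutane-1,2-dicarboxylate (meso) | CC(C)(C)OC(=O)[C@@H]1[C@H](C(=O)OC(C)(C)C)[C@@](C)(c2cc(O)c(C)c(=O)o2)[C@@]1(C)c1cc(O)c(C)c(=O)o1 | intermediate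
19 | di-tert-butyl 3,4-bis(4-methoxy-3-methyl-2-oxo-2H-pyran-6-yl)-3,4-dimethylcyclobutane-1,2-dicarboxylate (meso) | CC(C)(C)OC(=O)[C@@H]1[C@H](C(=O)OC(C)(C)C)[C@@](C)(c2cc(OC)c(C)c(=O)o2)[C@@]1(C)c1cc(OC)c(C)c(=O)o1 | intermediate
20 | 3,4-bis(4-methoxy-3-methyl-2-oxo-2H-pyran-6-yl)-3,4-dimethylcyclobutane-1,2-dicarboxylic acid (meso) | OC(=O)[C@@H]1[C@H](C(=O)O)[C@@](C)(c2cc(OC)c(C)c(=O)o2)[C@@]1(C)c1cc(OC)c(C)c(=O)o1 | intermediate
21 | cyclic anhydride of 20 (meso; anhydride ring and CH3 groups on the upper face, pyranones on the lower face) | O=C5[C@@H]1[C@H](C(=O)O5)[C@@](C)(c2cc(OC)c(C)c(=O)o2)[C@@]1(C)c1cc(OC)c(C)c(=O)o1 | intermediate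
22 | (1S,2R,3S,4R)-2-(methoxycarbonyl)-3,4-bis(4-methoxy-3-methyl-2-oxo-2H-pyran-6-yl)-3,4-dimethylcyclobutane-1-carboxylic acid | COC(=O)[C@@H]1[C@H](C(=O)O)[C@@](C)(c2cc(OC)c(C)c(=O)o2)[C@@]1(C)c1cc(OC)c(C)c(=O)o1 | target

## Step count and risks

Total steps: 13. Longest linear sequence: 13 steps (1 → 22).

**Step 2 (key step).** The trianion of 5 may aggregate or stay out of solution, the second enolisation next to the new quaternary centre may stall, or carboxylate O-methylation may compete. Fallback: the methyl groups are brought in with the ring instead of being added to it. The fallback sets out from 2, which is condensed with 2,3-dimethylmaleic anhydride (CC1=C(C)C(=O)OC1=O; AcOH, reflux) to N-(4-methoxybenzyl)-2,3-dimethylmaleimide F1. Benzophenone-sensitised irradiation of F1 with excess maleic anhydride (O=C1C=CC(=O)O1; MeCN, 350 nm) should give the cross [2+2] adduct, the cis,anti,cis imide anhydride F2, in which the ring-fusion methyls already stand cis to the anhydride carbonyls. Hydrolysis (H2O, THF, 50 °C) returns to the route at 7.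

**Step 8.** The second addition may stall because the first alkoxide closes onto the neighbouring aldehyde, or hydride transfer between that lactolate and an aldehyde may divert material. Fallback: the pyranones are built one after the other, so that an alkoxide never sits beside a free aldehyde. The fallback sets out from 10. NaBH4 (THF–MeOH, 0 °C) should reduce one activated carbonyl, and the hydroxymethyl N-Boc amide closes to the γ-lactone F3 (racemic, as are all compounds up to the return). F3 acylates dianion 15 by Claisen-type lactone opening to the hydroxymethyl 3,5-dioxo ester F4. DBU gives the hydroxymethyl 4-hydroxypyranone F5, and Me2SO4/K2CO3 gives the hydroxymethyl 4-methoxypyranone F6. Dess–Martin oxidation gives the pyranone aldehyde F7, addition of 15 the aldol adduct F8, and a second Dess–Martin oxidation the pyranone 3,5-dioxo ester F9. DBU then gives the hydroxypyranone methoxypyranone F10, and Me2SO4/K2CO3 returns to the route at 19.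

**Step 13.** Discrimination between the two enantiotopic carbonyls of the heavily substituted anhydride may be poor, or of the opposite sense. Fallback: resolution instead of induction, setting out from 21. Uncatalysed methanolysis (MeOH, DMAP cat., rt) gives the racemic half ester, that is 22 together with its enantiomer F11. Fractional crystallisation with 1-phenylethylamine (enantiomer chosen to give the less soluble salt with 22) should separate the 1-phenylethylammonium salt of 22, F12; one trial crystallisation settles the choice. Acidification of F12 returns to the route at 22.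

## Further compounds

F1 | step 2 | N-(4-methoxybenzyl)-2,3-dimethylmaleimide | CC1=C(C)C(=O)N(Cc2ccc(OC)cc2)C1=O
F2 | step 2 | cis,anti,cis 3,4-dimethylcyclobutanetetracarboxylic 1,2-anhydride 3,4-[N-(4-methoxybenzyl)imide] | O=C5[C@@H]1[C@H](C(=O)O5)[C@@]2(C)C(=O)N(Cc3ccc(OC)cc3)C(=O)[C@@]12C
F3 | step 8 | di-tert-butyl cis-fused 3,4-dimethylcyclobutane γ-lactone diester (racemic) | CC(C)(C)OC(=O)[C@@H]1[C@H](C(=O)OC(C)(C)C)[C@@]2(C)COC(=O)[C@@]12C
F4 | step 8 | hydroxymethyl 3,5-dioxo ester | CC(C)(C)OC(=O)[C@@H]1[C@H](C(=O)OC(C)(C)C)[C@@](C)(CO)[C@@]1(C)C(=O)CC(=O)C(C)C(=O)OCC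
F5 | step 8 | hydroxymethyl 4-hydroxypyranone | CC(C)(C)OC(=O)[C@@H]1[C@H](C(=O)OC(C)(C)C)[C@@](C)(CO)[C@@]1(C)c1cc(O)c(C)c(=O)o1
F6 | step 8 | hydroxymethyl 4-methoxypyranone | CC(C)(C)OC(=O)[C@@H]1[C@H](C(=O)OC(C)(C)C)[C@@](C)(CO)[C@@]1(C)c1cc(OC)c(C)c(=O)o1
F7 | step 8 | pyranone aldehyde | CC(C)(C)OC(=O)[C@@H]1[C@H](C(=O)OC(C)(C)C)[C@@](C)(C=O)[C@@]1(C)c1cc(OC)c(C)c(=O)o1
F8 | step 8 | aldol adduct | CC(C)(C)OC(=O)[C@@H]1[C@H](C(=O)OC(C)(C)C)[C@@](C)(C(O)CC(=O)C(C)C(=O)OCC)[C@@]1(C)c1cc(OC)c(C)c(=O)o1
F9 | step 8 | pyranone 3,5-dioxo ester | CC(C)(C)OC(=O)[C@@H]1[C@H](C(=O)OC(C)(C)C)[C@@](C)(C(=O)CC(=O)C(C)C(=O)OCC)[C@@]1(C)c1cc(OC)c(C)c(=O)o1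
F10 | step 8 | hydroxypyranone methoxypyranone | CC(C)(C)OC(=O)[C@@H]1[C@H](C(=O)OC(C)(C)C)[C@@](C)(c2cc(O)c(C)c(=O)o2)[C@@]1(C)c1cc(OC)c(C)c(=O)o1
F11 | step 13 | enantiomer of 22 | COC(=O)[C@H]1[C@@H](C(=O)O)[C@](C)(c2cc(OC)c(C)c(=O)o2)[C@]1(C)c1cc(OC)c(C)c(=O)o1
F12 | step 13 | 1-phenylethylammonium salt of 22 (amine stereochemistry not shown) | COC(=O)[C@@H]1[C@H](C(=O)[O-])[C@@](C)(c2cc(OC)c(C)c(=O)o2)[C@@]1(C)c1cc(OC)c(C)c(=O)o1.CC([NH3+])c1ccccc1
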